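**Plan**

- Retrosynthesis: the C12–Br bond goes back to the inverted alcohol; the side chain is cut at C3=C4 (Peterson olefination) and C5–C6 (γ-chloroallylboration) to a 2-(hydroxymethyl)oxocene. That ether is re-bridged from C13 to the C6 oxygen (a temporary ketal bond). The bridged ketal is then cut at C8–C9 and O–C13 into an iodomethyl dioxolane and an (E)-2-chloro-1-iodoalkenyl ethyl ketone.
- Enabling feature: the ring oxygen on C7 and the acetoxy oxygen on C6 are vicinal, and C13 is the other oxygen-bearing ring carbon. With C13 at the ketone level both oxygens can clamp it, so the oxocene arises as the large ring of an 8,10-dioxabicyclo[5.2.1]dec-3-ene.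
- Forward order: glycidate → α-silyloxy alkynyl ketone → I–Cl adduct. Nickel coupling with the solketal-derived iodide and in-flask transketalisation then form the dioxolane and the eight-membered ring together. Et3SiH/TiCl4 cleaves the temporary O–C13 bond to the cis-2,8-oxocene; side chain and bromide follow.
- Stereochemistry: C12 from methyl (R)-glycidate (inverted in the final bromination); C7 from (R)-solketal; C13 relayed from C7 through the bridged ketal and set by invertive hydride delivery; C5/C6 by the (Z)-γ-chloroallyl-Ipc2B reagent; ring alkene from anti I–Cl addition; enyne from Z-selective Peterson olefination.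

Key step: step 7

Numbering used in the text: chain carbons C1 (alkyne CH) to C15 (ethyl CH3); the ring oxygen joins C7 and C13.

**Route**

Step 1
Reactants: 1 methyl (2R)-oxirane-2-carboxylate; 2 ethynyltrimethylsilane
Product: 3 methyl (2R)-2-hydroxy-5-(trimethylsilyl)pent-4-ynoate
Conditions: 2, n-BuLi, toluene, 0 °C; Et2AlCl; then 1, 0 °C; aq. Rochelle salt
Reagents that add atoms: none
Why: Epoxide ring-opening alkynylation: the alkynylalane attacks the unsubstituted C3 of the glycidate by SN2, so the C2 stereocentre of 1 passes unchanged into the (R)-α-hydroxy ester that becomes C12.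

Step 2
Reactants: 3 methyl (2R)-2-hydroxy-5-(trimethylsilyl)pent-4-ynoate
Product: 4 methyl (2R)-2-[(tert-butyldimethylsilyl)oxy]-5-(trimethylsilyl)pent-4-ynoate
Conditions: TBSCl, imidazole, DMF, 25 °C
Reagents that add atoms: tert-butyldimethylsilyl chloride CC(C)(C)[Si](C)(C)Cl
Why: Silyl ether formation protects the secondary hydroxyl with a group that should survive Grignard reagents, the nickel coupling and TiCl4 at −78 °C; no stereocentre is touched.

Step 3
Reactants: 4 methyl (2R)-2-[(tert-butyldimethylsilyl)oxy]-5-(trimethylsilyl)pent-4-ynoate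
Product: 5 methyl (2R)-2-[(tert-butyldimethylsilyl)oxy]pent-4-ynoate
Conditions: K2CO3 (cat.), MeOH, 0 °C
Reagents that add atoms: none
Why: Base-catalysed methanolytic protodesilylation cleaves only the C(sp)–Si bond and frees the terminal alkyne needed for the later halogen addition, leaving the O–Si bond and the α-stereocentre intact.

Step 4
Reactants: 5 methyl (2R)-2-[(tert-butyldimethylsilyl)oxy]pent-4-ynoate
Product: 7 (4R)-4-[(tert-butyldimethylsilyl)oxy]hept-6-yn-3-one, via Weinreb amide 6 (not isolated)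
Conditions: MeNH(OMe)·HCl, i-PrMgCl, THF, −20 °C; then EtMgBr, 0 °C; aq. NH4Cl
Reagents that add atoms: N,O-dimethylhydroxylamine hydrochloride CNOC.Cl (atoms present in 6 only); ethylmagnesium bromide CC[Mg]Br
Why: Weinreb ketone synthesis: the magnesium amide converts the ester into the N-methoxy-N-methylamide, whose chelated tetrahedral adduct with EtMgBr collapses to the ethyl ketone only on work-up, so over-addition and α-epimerisation should be avoided.

Step 5
Reactants: 7 (4R)-4-[(tert-butyldimethylsilyl)oxy]hept-6-yn-3-one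
Product: 8 (4R,6E)-4-[(tert-butyldimethylsilyl)oxy]-6-chloro-7-iodohept-6-en-3-one
Conditions: ICl, Et4NCl, CH2Cl2, −78 → 0 °C
Reagents that add atoms: iodine monochloride ClI
Why: Electrophilic iodochlorination: the iodonium ion of the terminal alkyne is opened by chloride anti and at the internal carbon, which should give the (E)-2-chloro-1-iodoalkene with iodine cis to the chain, the geometry that becomes the ring alkene.

Step 6
Reactants: 9 [(4R)-2,2-dimethyl-1,3-dioxolan-4-yl]methanol
Product: 10 (4S)-4-(iodomethyl)-2,2-dimethyl-1,3-dioxolane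
Conditions: I2, PPh3, imidazole, CH2Cl2, 0 → 25 °C
Reagents that add atoms: iodine II
Why: Appel iodination of the primary alcohol; the stereocentre is not involved and only its descriptor changes from R to S.

Step 7
Reactants: 8 (4R,6E)-4-[(tert-butyldimethylsilyl)oxy]-6-chloro-7-iodohept-6-en-3-one; 10 (4S)-4-(iodomethyl)-2,2-dimethyl-1,3-dioxolane
Product: 12 (1R,3E,6R,7S)-6-[(tert-butyldimethylsilyl)oxy]-4-chloro-7-ethyl-8,10-dioxabicyclo[5.2.1]dec-3-ene, via keto acetonide 11 (not isolated)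
Conditions: NiBr2·glyme (10 mol %), 4,4'-di-tert-butyl-2,2'-bipyridine, Mn, NaI (cat.), DMA, 25 °C; then silica plug, CSA (cat.), CH2Cl2, 35 °C, acetone removed
Reagents that add atoms: none
Why: Ni(0) inserts into the C–I bond of 8, the primary radical from 10 is captured at nickel and reductive elimination forges the C8–C9 sp3–sp2 bond with retention of alkene geometry to give 11; acid then opens the acetonide and the C6/C7 diol ketalises the C13 ketone with loss of acetone, so the ring bond O–C13 forms together with the temporary O(C6)–C13 bond. The closest known reaction types are the nickel-catalysed cross-electrophile coupling of alkyl halides with alkenyl halides and the acid-catalysed keto-diol cyclisation to 6,8-dioxabicyclo[3.2.1]octane ketals, here in its two-carbon-larger form. The eight-membered ring (O, C7 to C13) closes by 8-exo-trig addition of the C7 oxygen to the C13 carbonyl/oxocarbenium carbon under thermodynamic control, and the five-membered dioxolane (C6, C7, C13 and both oxygens) closes in the same ketalisation. The new stereocentre C13 is fixed by C7, because the two-atom O–CH2 bridge can only span the large ring cis; it is inverted on purpose in step 8. The step needs activation of C(sp2)–I over both C–Cl bonds and retention of the iodine-cis-to-chain geometry, which the weaker C–I bond and the trans I/Cl arrangement (no syn β-chloride elimination at nickel) should secure. Intramolecular ketalisation over oligomerisation should be secured by dilution and by the chain-cis chloroalkene, which brings the C7 oxygen and C13 together.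

Step 8
Reactants: 12 (1R,3E,6R,7S)-6-[(tert-butyldimethylsilyl)oxy]-4-chloro-7-ethyl-8,10-dioxabicyclo[5.2.1]dec-3-ene
Product: 13 [(2R,4E,7R,8R)-7-[(tert-butyldimethylsilyl)oxy]-5-chloro-8-ethyl-3,6,7,8-tetrahydro-2H-oxocin-2-yl]methanol
Conditions: Et3SiH, TiCl4, CH2Cl2, −78 °C; aq. NaHCO3
Reagents that add atoms: none
Why: Invertive reductive ketal cleavage (ionic hydrogenation): TiCl4 binds the less hindered primary ketal oxygen, the C13–O(C6) bond ionises to the eight-membered oxocarbenium ion and Et3SiH delivers hydride to the face opposite both the departing titanium alkoxide and the C12 silyloxy group, which should set C13–H cis to C7–H and free the C6 hydroxyl.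

Step 9
Reactants: 13 [(2R,4E,7R,8R)-7-[(tert-butyldimethylsilyl)oxy]-5-chloro-8-ethyl-3,6,7,8-tetrahydro-2H-oxocin-2-yl]methanol
Product: 14 (2R,4E,7R,8R)-7-[(tert-butyldimethylsilyl)oxy]-5-chloro-8-ethyl-3,6,7,8-tetrahydro-2H-oxocine-2-carbaldehyde
Conditions: Dess–Martin periodinane, CH2Cl2, 0 → 25 °C
Reagents that add atoms: none
Why: Dess–Martin oxidation of the primary alcohol under near-neutral conditions should give the α-alkoxy aldehyde without epimerising C7; it is used crude.

Step 10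
Reactants: 14 (2R,4E,7R,8R)-7-[(tert-butyldimethylsilyl)oxy]-5-chloro-8-ethyl-3,6,7,8-tetrahydro-2H-oxocine-2-carbaldehyde; 15 3-chloroprop-1-ene
Product: 16 (1S,2S)-1-[(2R,4E,7R,8R)-7-[(tert-butyldimethylsilyl)oxy]-5-chloro-8-ethyl-3,6,7,8-tetrahydro-2H-oxocin-2-yl]-2-chlorobut-3-en-1-ol
Conditions: 15, LiN(c-C6H11)2 (from Cy2NH, n-BuLi), (+)-Ipc2BOMe, BF3·OEt2, THF–Et2O, −95 °C; then 14, −95 °C; ethanolamine work-up
Reagents that add atoms: none
Why: Brown-type γ-chloroallylboration through a chair transition state: the (Z)-γ-chloroallylborane gives the syn chlorohydrin and the isopinocampheyl groups derived from (−)-α-pinene direct attack to the Re face of the aldehyde, which should set C6 (S) and C5 (S) under reagent control.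

Step 11
Reactants: 16 (1S,2S)-1-[(2R,4E,7R,8R)-7-[(tert-butyldimethylsilyl)oxy]-5-chloro-8-ethyl-3,6,7,8-tetrahydro-2H-oxocin-2-yl]-2-chlorobut-3-en-1-ol
Product: 17 (1S,2S)-1-[(2R,4E,7R,8R)-7-[(tert-butyldimethylsilyl)oxy]-5-chloro-8-ethyl-3,6,7,8-tetrahydro-2H-oxocin-2-yl]-2-chlorobut-3-en-1-yl acetate
Conditions: Ac2O, pyridine, DMAP (cat.), CH2Cl2, 0 °C
Reagents that add atoms: acetic anhydride CC(=O)OC(C)=O
Why: Acylation installs the C6 acetate of the target and removes the free hydroxyl before the aldehyde is unmasked; pyridine is too weak a base to close the chlorohydrin to an epoxide.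

Step 12
Reactants: 17 (1S,2S)-1-[(2R,4E,7R,8R)-7-[(tert-butyldimethylsilyl)oxy]-5-chloro-8-ethyl-3,6,7,8-tetrahydro-2H-oxocin-2-yl]-2-chlorobut-3-en-1-yl acetate
Product: 18 (1S,2R)-1-[(2R,4E,7R,8R)-7-[(tert-butyldimethylsilyl)oxy]-5-chloro-8-ethyl-3,6,7,8-tetrahydro-2H-oxocin-2-yl]-2-chloro-3-oxopropyl acetate
Conditions: OsO4 (cat.), NaIO4, 2,6-lutidine, dioxane–H2O, 25 °C
Reagents that add atoms: osmium tetroxide O=[Os](=O)(=O)=O (catalytic, re-oxidised by sodium periodate [Na+].[O-][I](=O)(=O)=O)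
Why: Lemieux–Johnson oxidative cleavage of the monosubstituted terminal alkene; the trisubstituted ring chloroalkene is electron-poor and hindered and should be spared, and the descriptor at C5 changes only through CIP priority.

Step 13
Reactants: 18 (1S,2R)-1-[(2R,4E,7R,8R)-7-[(tert-butyldimethylsilyl)oxy]-5-chloro-8-ethyl-3,6,7,8-tetrahydro-2H-oxocin-2-yl]-2-chloro-3-oxopropyl acetate; 19 1,3-bis(triisopropylsilyl)prop-1-yne
Product: 20 (1S,2S,3Z)-1-[(2R,4E,7R,8R)-7-[(tert-butyldimethylsilyl)oxy]-5-chloro-8-ethyl-3,6,7,8-tetrahydro-2H-oxocin-2-yl]-2-chloro-6-(triisopropylsilyl)hex-3-en-5-yn-1-yl acetate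
Conditions: 19, n-BuLi, THF, −20 °C; then 18, −78 → 0 °C
Reagents that add atoms: none
Why: Peterson olefination: the lithiated bis-silylpropyne adds to the aldehyde and the β-silyl alkoxide eliminates silanolate in the flask, a process known to favour the (Z)-enyne in THF, and the fast elimination should outrun attack of the alkoxide on the neighbouring C–Cl bond.

Step 14
Reactants: 20 (1S,2S,3Z)-1-[(2R,4E,7R,8R)-7-[(tert-butyldimethylsilyl)oxy]-5-chloro-8-ethyl-3,6,7,8-tetrahydro-2H-oxocin-2-yl]-2-chloro-6-(triisopropylsilyl)hex-3-en-5-yn-1-yl acetate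
Product: 21 (1S,2S,3Z)-2-chloro-1-[(2R,4E,7R,8R)-5-chloro-8-ethyl-7-hydroxy-3,6,7,8-tetrahydro-2H-oxocin-2-yl]hex-3-en-5-yn-1-yl acetate
Conditions: TBAF, AcOH, THF, 0 → 25 °C
Reagents that add atoms: none
Why: Fluoride-mediated desilylation cleaves both the alkynyl C–Si and the secondary O–Si bond, and the acetic acid buffer should keep the acetate and the allylic chloride intact.

Step 15
Reactants: 21 (1S,2S,3Z)-2-chloro-1-[(2R,4E,7R,8R)-5-chloro-8-ethyl-7-hydroxy-3,6,7,8-tetrahydro-2H-oxocin-2-yl]hex-3-en-5-yn-1-yl acetate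
Product: 22 (1S,2S,3Z)-1-[(2R,4E,7S,8R)-7-bromo-5-chloro-8-ethyl-3,6,7,8-tetrahydro-2H-oxocin-2-yl]-2-chlorohex-3-en-5-yn-1-yl acetate
Conditions: CBr4, (n-Oct)3P, toluene, 70 °C
Reagents that add atoms: carbon tetrabromide BrC(Br)(Br)Br
Why: Appel-type bromination: bromide displaces the alkoxyphosphonium group by SN2 with inversion, converting the (12R)-alcohol into the (12S)-bromide trans to the C13 ethyl group.

**Compound list**

1 | methyl (2R)-oxirane-2-carboxylate | COC(=O)[C@H]1CO1 | starting material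
2 | ethynyltrimethylsilane | C#C[Si](C)(C)C | starting material
3 | methyl (2R)-2-hydroxy-5-(trimethylsilyl)pent-4-ynoate | COC(=O)[C@H](O)CC#C[Si](C)(C)C | intermediate
4 | methyl (2R)-2-[(tert-butyldimethylsilyl)oxy]-5-(trimethylsilyl)pent-4-ynoate | COC(=O)[C@H](O[Si](C)(C)C(C)(C)C)CC#C[Si](C)(C)C | intermediate
5 | methyl (2R)-2-[(tert-butyldimethylsilyl)oxy]pent-4-ynoate | COC(=O)[C@H](O[Si](C)(C)C(C)(C)C)CC#C | intermediate
6 | (2R)-2-[(tert-butyldimethylsilyl)oxy]-N-methoxy-N-methylpent-4-ynamide (Weinreb amide, not isolated) | CON(C)C(=O)[C@H](O[Si](C)(C)C(C)(C)C)CC#C | intermediate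
7 | (4R)-4-[(tert-butyldimethylsilyl)oxy]hept-6-yn-3-one | CCC(=O)[C@H](O[Si](C)(C)C(C)(C)C)CC#C | intermediate
8 | (4R,6E)-4-[(tert-butyldimethylsilyl)oxy]-6-chloro-7-iodohept-6-en-3-one | CCC(=O)[C@H](O[Si](C)(C)C(C)(C)C)C/C(Cl)=C\I | intermediate
9 | [(4R)-2,2-dimethyl-1,3-dioxolan-4-yl]methanol | CC1(C)OC[C@H](O1)CO | starting material
10 | (4S)-4-(iodomethyl)-2,2-dimethyl-1,3-dioxolane | CC1(C)OC[C@H](O1)CI | intermediate
11 | (4R,6E)-4-[(tert-butyldimethylsilyl)oxy]-6-chloro-8-[(4R)-2,2-dimethyl-1,3-dioxolan-4-yl]oct-6-en-3-one (keto acetonide, not isolated) | CC1(C)OC[C@H](O1)C/C=C(/Cl)C[C@@H](O[Si](C)(C)C(C)(C)C)C(=O)CC | intermediate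
12 | (1R,3E,6R,7S)-6-[(tert-butyldimethylsilyl)oxy]-4-chloro-7-ethyl-8,10-dioxabicyclo[5.2.1]dec-3-ene | O1C[C@H]2C/C=C(/Cl)C[C@@H](O[Si](C)(C)C(C)(C)C)[C@]1(CC)O2 | intermediate
13 | [(2R,4E,7R,8R)-7-[(tert-butyldimethylsilyl)oxy]-5-chloro-8-ethyl-3,6,7,8-tetrahydro-2H-oxocin-2-yl]methanol | OC[C@H]1C/C=C(/Cl)C[C@@H](O[Si](C)(C)C(C)(C)C)[C@@H](CC)O1 | intermediate
14 | (2R,4E,7R,8R)-7-[(tert-butyldimethylsilyl)oxy]-5-chloro-8-ethyl-3,6,7,8-tetrahydro-2H-oxocine-2-carbaldehyde | O=C[C@H]1C/C=C(/Cl)C[C@@H](O[Si](C)(C)C(C)(C)C)[C@@H](CC)O1 | intermediate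
15 | 3-chloroprop-1-ene (allyl chloride) | C=CCCl | starting material
16 | (1S,2S)-1-[(2R,4E,7R,8R)-7-[(tert-butyldimethylsilyl)oxy]-5-chloro-8-ethyl-3,6,7,8-tetrahydro-2H-oxocin-2-yl]-2-chlorobut-3-en-1-ol | C=C[C@H](Cl)[C@@H](O)[C@H]1C/C=C(/Cl)C[C@@H](O[Si](C)(C)C(C)(C)C)[C@@H](CC)O1 | intermediate
17 | (1S,2S)-1-[(2R,4E,7R,8R)-7-[(tert-butyldimethylsilyl)oxy]-5-chloro-8-ethyl-3,6,7,8-tetrahydro-2H-oxocin-2-yl]-2-chlorobut-3-en-1-yl acetate | C=C[C@H](Cl)[C@@H](OC(C)=O)[C@H]1C/C=C(/Cl)C[C@@H](O[Si](C)(C)C(C)(C)C)[C@@H](CC)O1 | intermediate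
18 | (1S,2R)-1-[(2R,4E,7R,8R)-7-[(tert-butyldimethylsilyl)oxy]-5-chloro-8-ethyl-3,6,7,8-tetrahydro-2H-oxocin-2-yl]-2-chloro-3-oxopropyl acetate | O=C[C@H](Cl)[C@@H](OC(C)=O)[C@H]1C/C=C(/Cl)C[C@@H](O[Si](C)(C)C(C)(C)C)[C@@H](CC)O1 | intermediate
19 | 1,3-bis(triisopropylsilyl)prop-1-yne | CC(C)[Si](C(C)C)(C(C)C)CC#C[Si](C(C)C)(C(C)C)C(C)C | starting material
20 | (1S,2S,3Z)-1-[(2R,4E,7R,8R)-7-[(tert-butyldimethylsilyl)oxy]-5-chloro-8-ethyl-3,6,7,8-tetrahydro-2H-oxocin-2-yl]-2-chloro-6-(triisopropylsilyl)hex-3-en-5-yn-1-yl acetate | CC(C)[Si](C(C)C)(C(C)C)C#C/C=C\[C@H](Cl)[C@@H](OC(C)=O)[C@H]1C/C=C(/Cl)C[C@@H](O[Si](C)(C)C(C)(C)C)[C@@H](CC)O1 | intermediate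
21 | (1S,2S,3Z)-2-chloro-1-[(2R,4E,7R,8R)-5-chloro-8-ethyl-7-hydroxy-3,6,7,8-tetrahydro-2H-oxocin-2-yl]hex-3-en-5-yn-1-yl acetate | C#C/C=C\[C@H](Cl)[C@@H](OC(C)=O)[C@H]1C/C=C(/Cl)C[C@@H](O)[C@@H](CC)O1 | intermediate
22 | (1S,2S,3Z)-1-[(2R,4E,7S,8R)-7-bromo-5-chloro-8-ethyl-3,6,7,8-tetrahydro-2H-oxocin-2-yl]-2-chlorohex-3-en-5-yn-1-yl acetate | C#C/C=C\[C@H](Cl)[C@@H](OC(C)=O)[C@H]1C/C=C(/Cl)C[C@H](Br)[C@@H](CC)O1 | target

**Totals and risks**

Total step count: 15. Longest linear sequence: 14 steps (steps 1 to 5 and 7 to 15, from methyl (2R)-oxirane-2-carboxylate).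

Steps most likely to fail:

Step 7. What may go wrong: homocoupling or reduction of the iodoalkene, loss of alkene geometry at nickel, or oligomeric ketal exchange in place of the strained bridged closure. The fallback sets out from 7 and returns at 12, and closes the large ring at the C9=C10 double bond instead. Gold(I)-catalysed Markovnikov hydrochlorination of the terminal alkyne (HCl·DMPU) should give (4R)-4-[(tert-butyldimethylsilyl)oxy]-6-chlorohept-6-en-3-one F1. Acid-catalysed ketalisation with commercial (2R)-pent-4-ene-1,2-diol (CSA, benzene, water removed, with re-equilibration of the unwanted ketal epimer) should give the cis dioxolane (2S,4R)-2-[(1R)-1-[(tert-butyldimethylsilyl)oxy]-3-chlorobut-3-en-1-yl]-2-ethyl-4-(prop-2-en-1-yl)-1,3-dioxolane F2. Ring-closing metathesis of the 2-chloroalkene with the allyl group (second-generation ruthenium benzylidene catalyst, toluene, 80 °C, high dilution) would then deliver 12.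

Step 8. What may go wrong: ionisation of the other ketal C–O bond (leading to a nine-membered ether), hydride delivery from the wrong face, or Lewis-acid loss of the silyl ether. The fallback sets out from 8 and returns at 13 without a bridged ketal. Commercial (R)-glycidyl butanoate is opened with LiI/AcOH to (2S)-2-hydroxy-3-iodopropyl butanoate F3 and silylated (TESCl, imidazole) to (2S)-3-iodo-2-[(triethylsilyl)oxy]propyl butanoate F4. Coupling with 8 under the nickel conditions of step 7 gives (2R,4E,7R)-7-[(tert-butyldimethylsilyl)oxy]-5-chloro-8-oxo-2-[(triethylsilyl)oxy]dec-4-en-1-yl butanoate F5. Reductive etherification (BiBr3 cat., Et3SiH, MeCN, 0 °C) joins the C7 silyloxy oxygen to the C13 ketone and should give the 2,8-cis ether [(2R,4E,7R,8R)-7-[(tert-butyldimethylsilyl)oxy]-5-chloro-8-ethyl-3,6,7,8-tetrahydro-2H-oxocin-2-yl]methyl butanoate F6, hydride entering anti to the C12 silyloxy group. Methanolysis (K2CO3, MeOH) then gives 13.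

Step 13. What may go wrong: enolisation or β-elimination of the α-chloro-β-acetoxy aldehyde by the lithium reagent, chloride displacement by the intermediate alkoxide, or erosion of Z-selectivity. The fallback sets out from 18 and returns at 20 by a route with no free alkoxide. Stork–Zhao olefination (Ph3P=CHI from the phosphonium iodide and NaHMDS, THF–HMPA, −78 °C) should give (1S,2S,3Z)-1-[(2R,4E,7R,8R)-7-[(tert-butyldimethylsilyl)oxy]-5-chloro-8-ethyl-3,6,7,8-tetrahydro-2H-oxocin-2-yl]-2-chloro-4-iodobut-3-en-1-yl acetate F7. Sonogashira coupling with ethynyltriisopropylsilane (Pd(PPh3)4, CuI, i-Pr2NH, 0 °C) then gives 20.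

**Further compounds**

F1 | step 7 | (4R)-4-[(tert-butyldimethylsilyl)oxy]-6-chlorohept-6-en-3-one | CCC(=O)[C@H](O[Si](C)(C)C(C)(C)C)CC(Cl)=C
F2 | step 7 | (2S,4R)-2-[(1R)-1-[(tert-butyldimethylsilyl)oxy]-3-chlorobut-3-en-1-yl]-2-ethyl-4-(prop-2-en-1-yl)-1,3-dioxolane | O1C[C@@H](CC=C)O[C@@]1(CC)[C@H](O[Si](C)(C)C(C)(C)C)CC(Cl)=C
F3 | step 8 | (2S)-2-hydroxy-3-iodopropyl butanoate | CCCC(=O)OC[C@H](O)CI
F4 | step 8 | (2S)-3-iodo-2-[(triethylsilyl)oxy]propyl butanoate | CCCC(=O)OC[C@H](O[Si](CC)(CC)CC)CI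
F5 | step 8 | (2R,4E,7R)-7-[(tert-butyldimethylsilyl)oxy]-5-chloro-8-oxo-2-[(triethylsilyl)oxy]dec-4-en-1-yl butanoate | CCCC(=O)OC[C@H](O[Si](CC)(CC)CC)C/C=C(/Cl)C[C@@H](O[Si](C)(C)C(C)(C)C)C(=O)CC
F6 | step 8 | [(2R,4E,7R,8R)-7-[(tert-butyldimethylsilyl)oxy]-5-chloro-8-ethyl-3,6,7,8-tetrahydro-2H-oxocin-2-yl]methyl butanoate | CCCC(=O)OC[C@H]1C/C=C(/Cl)C[C@@H](O[Si](C)(C)C(C)(C)C)[C@@H](CC)O1
F7 | step 13 | (1S,2S,3Z)-1-[(2R,4E,7R,8R)-7-[(tert-butyldimethylsilyl)oxy]-5-chloro-8-ethyl-3,6,7,8-tetrahydro-2H-oxocin-2-yl]-2-chloro-4-iodobut-3-en-1-yl acetate | I/C=C\[C@H](Cl)[C@@H](OC(C)=O)[C@H]1C/C=C(/Cl)C[C@@H](O[Si](C)(C)C(C)(C)C)[C@@H](CC)O1
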